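**Plan**

- Cuts, in retrosynthetic order: the O–Si bond; the Z alkene back to an aryl alkyne and its C(sp)–phenyl bond; the O–CH3 and C4–CH2 bonds of the quaternary centre back to a methoxy-para-quinone; the quinone back to a 2-methoxyphenol ring; the furan C2=C3 bond back to an aryl ester of a 2-hydroxybenzophenone; last, the ester C–O and the benzophenone aryl–C(=O) bonds.
- Enabling feature: in the benzofuran, C3 bears the phenyl group and C2 the CH2 linker. These two furan carbons map onto the ketone carbon of a 2-hydroxybenzophenone and the carbonyl carbon of its O-arylacetyl ester, with O1–C2 and C3–C3a already in place.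
- Forward order: Friedel–Crafts benzoylation, selective silylation and esterification give the keto ester. The furan ring, the only ring made, then closes at C2=C3. The side ring is debenzylated and oxidised to the quinone, which is propargylated, O-methylated, arylated and semi-hydrogenated before desilylation.
- Stereochemistry: the single stereocentre (4R) comes from catalyst-controlled Si-face propargylation of the quinone C4 carbonyl with a chiral 3,3'-dibromo-BINOL. The Z alkene comes from syn addition of H2 to the aryl alkyne.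
- The latent quinone ring is carried as a benzyl-protected 2-methoxyphenol, so that a phenol-selective oxidation unveils it without touching the electron-rich benzofuran.

Key step: step 4

Assumption: the antipode of 3,3'-dibromo-BINOL that delivers the propargyl group to the Si face of the quinone carbonyl is identified from the configuration found for 12, and the route is written for that diol.

Shorthand used in the step lines: BfCH2 = [6-methoxy-3-phenyl-5-(triisopropylsilyloxy)-1-benzofuran-2-yl]methyl; TIPS = triisopropylsilyl.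

**Route**

Step 1
Reactants: 1 2-methoxybenzene-1,4-diol; 2 benzoic acid
Product: 3 (2,5-dihydroxy-4-methoxyphenyl)(phenyl)methanone
Conditions: BF3·OEt2 (neat, excess), 90 °C, argon; aqueous work-up
Reagents that add atoms: none
Why: Friedel–Crafts acylation with the acid activated by BF3 should go to C5 of 1, which is para to the methoxy group and ortho to a hydroxyl and so is the most nucleophilic and least crowded position, while the boron chelate of the resulting ortho-hydroxy ketone deactivates the ring against a second acylation.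

Step 2
Reactants: 3 (2,5-dihydroxy-4-methoxyphenyl)(phenyl)methanone
Product: 4 [2-hydroxy-4-methoxy-5-(triisopropylsilyloxy)phenyl](phenyl)methanone
Conditions: iPr3SiCl (1.05 equiv), imidazole, DMF, 0 °C to rt
Reagents that add atoms: chlorotriisopropylsilane, CC(C)[Si](Cl)(C(C)C)C(C)C
Why: Imidazole-promoted silyl ether formation should be selective for the 5-OH, because the 2-OH is held in a hydrogen bond to the benzoyl carbonyl and is far less nucleophilic.

Step 3
Reactants: 4 [2-hydroxy-4-methoxy-5-(triisopropylsilyloxy)phenyl](phenyl)methanone; 5 [3-(benzyloxy)-4-methoxyphenyl]acetic acid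
Product: 6 2-benzoyl-5-methoxy-4-(triisopropylsilyloxy)phenyl [3-(benzyloxy)-4-methoxyphenyl]acetate
Conditions: DCC, DMAP (cat.), CH2Cl2, 0 °C to rt
Reagents that add atoms: none
Why: In this Steglich esterification the acylpyridinium ion formed from the O-acylisourea and DMAP acylates even the hydrogen-bonded phenol, and low temperature with only catalytic base keeps the arylacetate enolate from condensing onto the benzophenone carbonyl (coumarin formation).

Step 4
Reactants: 6 2-benzoyl-5-methoxy-4-(triisopropylsilyloxy)phenyl [3-(benzyloxy)-4-methoxyphenyl]acetate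
Product: 7 2-[3-(benzyloxy)-4-methoxybenzyl]-6-methoxy-3-phenyl-5-(triisopropylsilyloxy)-1-benzofuran
Conditions: TiCl3, Zn dust, DME, reflux; 6 added slowly by syringe pump (high dilution)
Reagents that add atoms: none
Why: Zinc reduces TiCl3 to low-valent titanium, which transfers electrons to the diaryl ketone of 6 to give a titanium-bound ketyl; this carbon adds to the neighbouring aryl ester carbonyl, and the resulting titanium diolate gives up both oxygen atoms to the oxophilic metal, leaving the C2=C3 double bond. The closest known reaction type is the McMurry-type reductive oxo-ester cyclisation of 2-acyloxyaryl ketones to benzofurans. The furan ring closes in a 5-exo-trig mode: the ketyl carbon (future C3) attacks the ester C=O (future C2), whose oxygen stays outside the ring until it is removed. No stereocentre is formed. The step needs intramolecular ketone–ester coupling to win over intermolecular ketone–ketone coupling and over simple reduction of the ketone; the five-membered ring, slow addition at high dilution and the reluctance of esters to couple with each other should secure this, and the substitution pattern of the benzofuran is fixed beforehand by the O-acylated hydroxybenzophenone, so no regiochemical choice arises. The benzyl ether, the aryl silyl ether and the methyl ethers carry no reducible carbonyl and are expected to pass unchanged.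

Step 5
Reactants: 7 2-[3-(benzyloxy)-4-methoxybenzyl]-6-methoxy-3-phenyl-5-(triisopropylsilyloxy)-1-benzofuran
Product: 8 2-methoxy-5-(BfCH2)phenol
Conditions: H2 (1 atm), 10% Pd/C, EtOAc/EtOH, rt
Reagents that add atoms: none
Why: Catalytic hydrogenolysis of a benzyl aryl ether is fast on Pd/C at room temperature, whereas the aromatic furan, the aryl silyl ether and the diarylmethane C–C bonds are not reduced.

Step 6
Reactants: 8 2-methoxy-5-(BfCH2)phenol
Product: 9 5-methoxy-2-(BfCH2)cyclohexa-2,5-diene-1,4-dione
Conditions: ON(SO3K)2 (2.5 equiv), KH2PO4, acetone/H2O, rt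
Reagents that add atoms: dipotassium nitrosodisulfonate, [K+].[K+].[O]N(S(=O)(=O)[O-])S(=O)(=O)[O-]
Why: In this Teuber oxidation the nitroxide abstracts the phenolic hydrogen and a second equivalent adds at the free para position and collapses to the para-quinone, a radical pathway open only to the free phenol, so the silylated benzofuran is left alone where a one-electron metal oxidant would not discriminate.

Step 7
Reactants: 9 5-methoxy-2-(BfCH2)cyclohexa-2,5-diene-1,4-dione; 10 4,4,5,5-tetramethyl-2-(propa-1,2-dien-1-yl)-1,3,2-dioxaborolane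
Product: 12 (4R)-4-hydroxy-5-methoxy-2-(BfCH2)-4-(prop-2-yn-1-yl)cyclohexa-2,5-dien-1-one, via quinol pinacol borate 11 (not isolated)
Conditions: 3,3'-dibromo-BINOL (20 mol%, of the handedness that delivers the 4R quinol), PhMe, 0 °C to rt; aqueous NaHCO3 work-up
Reagents that add atoms: none
Why: Proposed new method: enantioselective propargylation of a quinone carbonyl, in which the diol exchanges one B–O bond of 10 to give a more Lewis-acidic chiral allenylboronate that binds the C4 carbonyl and transfers its γ-carbon through a closed six-membered SE2′ transition state to the Si face, setting the (4R) centre under catalyst control; C4 (next to the methoxy-bearing C5) is the more electrophilic carbonyl because C1 is deactivated as a vinylogous ester and is flanked by the BfCH2 group, the facial bias rests on the difference between the methoxy-substituted and the unsubstituted ring arm, and the closest known reaction type is the biphenol-catalysed asymmetric propargylation of aryl and alkenyl ketones with allenylboronates.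

Step 8
Reactants: 12 (4R)-4-hydroxy-5-methoxy-2-(BfCH2)-4-(prop-2-yn-1-yl)cyclohexa-2,5-dien-1-one
Product: 14 (4R)-4,5-dimethoxy-2-(BfCH2)-4-(prop-2-yn-1-yl)cyclohexa-2,5-dien-1-one, via sodium quinol alkoxide 13 (not isolated)
Conditions: NaH, MeI, THF, 0 °C to rt
Reagents that add atoms: iodomethane, CI
Why: In this Williamson ether synthesis the tertiary quinol alkoxide should be methylated by MeI at 0 °C faster than it can rearrange, NaH in THF does not touch the terminal alkyne or the aryl silyl ether, and the stereocentre is not involved.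

Step 9
Reactants: 14 (4R)-4,5-dimethoxy-2-(BfCH2)-4-(prop-2-yn-1-yl)cyclohexa-2,5-dien-1-one; 15 iodobenzene
Product: 16 (4R)-4,5-dimethoxy-2-(BfCH2)-4-(3-phenylprop-2-yn-1-yl)cyclohexa-2,5-dien-1-one
Conditions: PdCl2(PPh3)2 (cat.), CuI (cat.), Et3N, THF, rt, argon
Reagents that add atoms: none
Why: Sonogashira coupling of a terminal alkyne with an aryl iodide proceeds at room temperature under amine base, conditions under which the dienone, the quinol ether and the silyl ether are inert and the stereocentre is untouched.

Step 10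
Reactants: 16 (4R)-4,5-dimethoxy-2-(BfCH2)-4-(3-phenylprop-2-yn-1-yl)cyclohexa-2,5-dien-1-one
Product: 17 (4R)-4,5-dimethoxy-2-(BfCH2)-4-[(2Z)-3-phenylprop-2-en-1-yl]cyclohexa-2,5-dien-1-one
Conditions: H2 (1 atm), Pd/CaCO3 poisoned with Pb(OAc)2, quinoline, EtOAc, rt; stopped after one equivalent of H2
Reagents that add atoms: none
Why: In this Lindlar semi-hydrogenation syn delivery of H2 on the lead-poisoned palladium surface gives the Z alkene, and the quinoline-moderated catalyst should reduce the alkyne far faster than the trisubstituted conjugated double bonds of the dienone or the product styrene.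

Step 11
Reactants: 17 (4R)-4,5-dimethoxy-2-(BfCH2)-4-[(2Z)-3-phenylprop-2-en-1-yl]cyclohexa-2,5-dien-1-one
Product: 18 (4R)-2-[(5-hydroxy-6-methoxy-3-phenyl-1-benzofuran-2-yl)methyl]-4,5-dimethoxy-4-[(2Z)-3-phenylprop-2-en-1-yl]cyclohexa-2,5-dien-1-one
Conditions: Bu4NF, AcOH, THF, 0 °C
Reagents that add atoms: none
Why: Fluoride-induced cleavage of the aryl silyl ether is driven by Si–F bond formation, and the acetic acid buffer protonates the phenoxide at once so that the quinol ether dienone and the Z-styrene are not exposed to basic fluoride.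

**Compound list**

1 | 2-methoxybenzene-1,4-diol | COc1cc(O)ccc1O | starting material
2 | benzoic acid | OC(=O)c1ccccc1 | starting material
3 | (2,5-dihydroxy-4-methoxyphenyl)(phenyl)methanone | COc1cc(O)c(C(=O)c2ccccc2)cc1O | intermediate
4 | [2-hydroxy-4-methoxy-5-(triisopropylsilyloxy)phenyl](phenyl)methanone | COc1cc(O)c(C(=O)c2ccccc2)cc1O[Si](C(C)C)(C(C)C)C(C)C | intermediate
5 | [3-(benzyloxy)-4-methoxyphenyl]acetic acid | COc1ccc(CC(=O)O)cc1OCc1ccccc1 | starting material
6 | 2-benzoyl-5-methoxy-4-(triisopropylsilyloxy)phenyl [3-(benzyloxy)-4-methoxyphenyl]acetate | COc1ccc(CC(=O)Oc2cc(OC)c(O[Si](C(C)C)(C(C)C)C(C)C)cc2C(=O)c2ccccc2)cc1OCc1ccccc1 | intermediate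
7 | 2-[3-(benzyloxy)-4-methoxybenzyl]-6-methoxy-3-phenyl-5-(triisopropylsilyloxy)-1-benzofuran | COc1ccc(Cc2oc3cc(OC)c(O[Si](C(C)C)(C(C)C)C(C)C)cc3c2-c2ccccc2)cc1OCc1ccccc1 | intermediate
8 | 2-methoxy-5-{[6-methoxy-3-phenyl-5-(triisopropylsilyloxy)-1-benzofuran-2-yl]methyl}phenol | COc1ccc(Cc2oc3cc(OC)c(O[Si](C(C)C)(C(C)C)C(C)C)cc3c2-c2ccccc2)cc1O | intermediate
9 | 5-methoxy-2-{[6-methoxy-3-phenyl-5-(triisopropylsilyloxy)-1-benzofuran-2-yl]methyl}cyclohexa-2,5-diene-1,4-dione | COC1=CC(=O)C(Cc2oc3cc(OC)c(O[Si](C(C)C)(C(C)C)C(C)C)cc3c2-c2ccccc2)=CC1=O | intermediate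
10 | 4,4,5,5-tetramethyl-2-(propa-1,2-dien-1-yl)-1,3,2-dioxaborolane (allenylboronic acid pinacol ester) | C=C=CB1OC(C)(C)C(C)(C)O1 | starting material
11 | (4R)-5-methoxy-2-{[6-methoxy-3-phenyl-5-(triisopropylsilyloxy)-1-benzofuran-2-yl]methyl}-4-(prop-2-yn-1-yl)-4-[(4,4,5,5-tetramethyl-1,3,2-dioxaborolan-2-yl)oxy]cyclohexa-2,5-dien-1-one | COC1=CC(=O)C(Cc2oc3cc(OC)c(O[Si](C(C)C)(C(C)C)C(C)C)cc3c2-c2ccccc2)=C[C@@]1(CC#C)OB1OC(C)(C)C(C)(C)O1 | intermediate
12 | (4R)-4-hydroxy-5-methoxy-2-{[6-methoxy-3-phenyl-5-(triisopropylsilyloxy)-1-benzofuran-2-yl]methyl}-4-(prop-2-yn-1-yl)cyclohexa-2,5-dien-1-one | COC1=CC(=O)C(Cc2oc3cc(OC)c(O[Si](C(C)C)(C(C)C)C(C)C)cc3c2-c2ccccc2)=C[C@@]1(CC#C)O | intermediate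
13 | sodium alkoxide of 12 (O–Na in place of O–H at C4, 4R) | COC1=CC(=O)C(Cc2oc3cc(OC)c(O[Si](C(C)C)(C(C)C)C(C)C)cc3c2-c2ccccc2)=C[C@@]1(CC#C)[O-].[Na+] | intermediate
14 | (4R)-4,5-dimethoxy-2-{[6-methoxy-3-phenyl-5-(triisopropylsilyloxy)-1-benzofuran-2-yl]methyl}-4-(prop-2-yn-1-yl)cyclohexa-2,5-dien-1-one | COC1=CC(=O)C(Cc2oc3cc(OC)c(O[Si](C(C)C)(C(C)C)C(C)C)cc3c2-c2ccccc2)=C[C@@]1(CC#C)OC | intermediate
15 | iodobenzene | Ic1ccccc1 | starting material
16 | (4R)-4,5-dimethoxy-2-{[6-methoxy-3-phenyl-5-(triisopropylsilyloxy)-1-benzofuran-2-yl]methyl}-4-(3-phenylprop-2-yn-1-yl)cyclohexa-2,5-dien-1-one | COC1=CC(=O)C(Cc2oc3cc(OC)c(O[Si](C(C)C)(C(C)C)C(C)C)cc3c2-c2ccccc2)=C[C@@]1(CC#Cc1ccccc1)OC | intermediate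
17 | (4R)-4,5-dimethoxy-2-{[6-methoxy-3-phenyl-5-(triisopropylsilyloxy)-1-benzofuran-2-yl]methyl}-4-[(2Z)-3-phenylprop-2-en-1-yl]cyclohexa-2,5-dien-1-one | COC1=CC(=O)C(Cc2oc3cc(OC)c(O[Si](C(C)C)(C(C)C)C(C)C)cc3c2-c2ccccc2)=C[C@@]1(C/C=C\c1ccccc1)OC | intermediate
18 | (4R)-2-[(5-hydroxy-6-methoxy-3-phenyl-1-benzofuran-2-yl)methyl]-4,5-dimethoxy-4-[(2Z)-3-phenylprop-2-en-1-yl]cyclohexa-2,5-dien-1-one | COC1=CC(=O)C(Cc2oc3cc(OC)c(O)cc3c2-c2ccccc2)=C[C@@]1(C/C=C\c1ccccc1)OC | target

**Summary**

Total step count: 11. Longest linear sequence: 11 steps (1 to 18); compounds 2, 5, 10 and 15 are commercial and enter directly.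

Steps most likely to fail:

1. Step 7 (propargylation of the quinone). Facial selectivity may be poor, an uncatalysed background addition may erode the enantiomeric purity, or addition may occur at the other carbonyl. The fallback sets out from 9 and comes back at 12. The quinone 9 is treated in THF at −78 °C with allenylmagnesium bromide (from propargyl bromide, Mg and catalytic HgCl2), a known type of 1,2-addition of an organomagnesium reagent to the more electrophilic carbonyl of an alkoxyquinone, to give the racemic propargyl quinol F1. The enantiomers of F1 are then separated by preparative HPLC on a cellulose tris(3,5-dimethylphenylcarbamate) stationary phase, and the (4R) antipode is carried on as 12.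

2. Step 4 (titanium-mediated ring closure). Intermolecular pinacol-type coupling of the benzophenone may compete, the ketone may be reduced before it cyclises, or the aryl ester may be cleaved reductively. The fallback sets out from 4 and comes back at 7, and forms the same C2=C3 bond by a polar route. The phenol 4 is O-alkylated with 2-bromo-1-[3-(benzyloxy)-4-methoxyphenyl]ethan-1-one F2 (made from the commercial acetophenone with CuBr2) using K2CO3 in refluxing acetone. The resulting aryl phenacyl ether F3 undergoes intramolecular aldol condensation onto the benzophenone carbonyl in the same flask (Rap–Stoermer reaction) to give the 2-aroyl-3-phenylbenzofuran F4. The diaryl ketone of F4 is then deoxygenated to CH2 by ionic hydrogenation with Et3SiH and CF3CO2H in CH2Cl2, which gives 7.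

3. Step 10 (semi-hydrogenation). Over-reduction of the new alkene, partial reduction of the dienone or Z-to-E isomerisation on the catalyst may occur. The fallback sets out from 14 and comes back at 17, bypassing step 9 as well. The terminal alkyne 14 is iodinated with N-iodosuccinimide and catalytic AgNO3 in acetone to the 1-iodoalkyne F5. Diimide reduction (2-nitrobenzenesulfonyl hydrazide, Et3N), which does not reduce the conjugated dienone, gives the (Z)-iodoalkene F6. Suzuki–Miyaura coupling of F6 with phenylboronic acid (Pd(PPh3)4, K3PO4, THF/H2O, 40 °C) proceeds with retention of the double-bond geometry and gives 17.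

Further compounds
F1 | step 7 | racemic 4-hydroxy-5-methoxy-2-{[6-methoxy-3-phenyl-5-(triisopropylsilyloxy)-1-benzofuran-2-yl]methyl}-4-(prop-2-yn-1-yl)cyclohexa-2,5-dien-1-one | COC1=CC(=O)C(Cc2oc3cc(OC)c(O[Si](C(C)C)(C(C)C)C(C)C)cc3c2-c2ccccc2)=CC1(CC#C)O
F2 | step 4 | 2-bromo-1-[3-(benzyloxy)-4-methoxyphenyl]ethan-1-one | COc1ccc(C(=O)CBr)cc1OCc1ccccc1
F3 | step 4 | 2-[2-benzoyl-5-methoxy-4-(triisopropylsilyloxy)phenoxy]-1-[3-(benzyloxy)-4-methoxyphenyl]ethan-1-one | COc1ccc(C(=O)COc2cc(OC)c(O[Si](C(C)C)(C(C)C)C(C)C)cc2C(=O)c2ccccc2)cc1OCc1ccccc1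
F4 | step 4 | [3-(benzyloxy)-4-methoxyphenyl][6-methoxy-3-phenyl-5-(triisopropylsilyloxy)-1-benzofuran-2-yl]methanone | COc1ccc(C(=O)c2oc3cc(OC)c(O[Si](C(C)C)(C(C)C)C(C)C)cc3c2-c2ccccc2)cc1OCc1ccccc1
F5 | step 10 | (4R)-4-(3-iodoprop-2-yn-1-yl)-4,5-dimethoxy-2-{[6-methoxy-3-phenyl-5-(triisopropylsilyloxy)-1-benzofuran-2-yl]methyl}cyclohexa-2,5-dien-1-one | COC1=CC(=O)C(Cc2oc3cc(OC)c(O[Si](C(C)C)(C(C)C)C(C)C)cc3c2-c2ccccc2)=C[C@@]1(CC#CI)OC
F6 | step 10 | (4R)-4-[(2Z)-3-iodoprop-2-en-1-yl]-4,5-dimethoxy-2-{[6-methoxy-3-phenyl-5-(triisopropylsilyloxy)-1-benzofuran-2-yl]methyl}cyclohexa-2,5-dien-1-one | COC1=CC(=O)C(Cc2oc3cc(OC)c(O[Si](C(C)C)(C(C)C)C(C)C)cc3c2-c2ccccc2)=C[C@@]1(C/C=C\I)OC
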